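**Retrosynthetic overview**
1. Target 31 ⇐ diol 30 (two acetylations) ⇐ bis-silyl ether 29; the propanoate is installed before ring closure, so the three esters never have to be differentiated.
2. Ring C (eleven-membered, formed last) ⇐ allene aldehyde 28 by a nickel-catalysed reductive allene–aldehyde macrocyclisation (proposed new step: C5'–C2'' bond, Z-alkene, its methyl group and the allylic carbinol in one operation).
3. 28 ⇐ keto aldehyde 20 (asymmetric propargylation for C2', propionylation, methylenation, alkyne-to-allene homologation); 20 ⇐ enone 14 by conjugate crotylation (sets C3, C1' and the ring fusion C3a).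
4. Ring B (five-membered, formed second) ⇐ ring A enone 6 by cyclopentene annulation (copper conjugate addition sets the quaternary carbon, then aldol condensation); the C5 chain comes from α'-alkylation.
5. Ring A (six-membered, present from the start) ⇐ ketal 1 by Saegusa dehydrogenation and CBS reduction, the source of absolute configuration.

Assumption: the given SMILES defines the absolute configuration, and 1, 7, 12, 15, 16 and 21 are taken as catalogue compounds.
Abbreviations and locants: TBS = tert-butyldimethylsilyl, TBSO = its ether oxygen, TES = triethylsilyl. The hydrindane core keeps inden-4-one numbering (C1–C7a) from 11 on. C1'–C5' is the chain on C3 counted from the ring and C1''–C2'' the chain on C5.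

Step 1
Reactants: 1 7-methyl-1,4-dioxaspiro[4.5]decan-8-one (racemic)
Product: 3 7-methyl-1,4-dioxaspiro[4.5]dec-6-en-8-one, via trimethylsilyl enol ether 2 (not isolated)
Conditions: TMSCl, NaI, Et3N, MeCN, 23 °C; then Pd(OAc)2 (1.05 equiv), MeCN, 23 °C
Reagents that add atoms: none
Why: The more substituted (thermodynamic) silyl enol ether forms under equilibrating conditions, and Saegusa–Ito dehydrogenation (divalent palladium enolate, β-hydride elimination toward C6, zerovalent palladium released) gives the 2-methyl enone; the racemic centre of 1 is destroyed.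

Step 2
Reactants: 3 7-methyl-1,4-dioxaspiro[4.5]dec-6-en-8-one
Product: 4 (S)-7-methyl-1,4-dioxaspiro[4.5]dec-6-en-8-ol
Conditions: (R)-1-methyl-3,3-diphenyltetrahydro-1H,3H-pyrrolo[1,2-c][1,3,2]oxazaborole (10 mol %), BH3·SMe2, THF, −20 °C; MeOH
Reagents that add atoms: none
Why: Corey–Bakshi–Shibata reduction, in which the alkenyl side of the α-methyl enone acts as the large group, so the (R)-oxazaborolidine gives the (S)-allylic alcohol (the future acetoxy carbon C7, source of all absolute configuration).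

Step 3
Reactants: 4 (S)-7-methyl-1,4-dioxaspiro[4.5]dec-6-en-8-ol
Product: 5 (S)-8-(TBSO)-7-methyl-1,4-dioxaspiro[4.5]dec-6-ene
Conditions: TBSCl, imidazole, DMF, 23 °C
Reagents that add atoms: tert-butyldimethylsilyl chloride, CC(C)(C)[Si](C)(C)Cl
Why: Imidazole-mediated silylation of the secondary allylic alcohol; the bulky, non-coordinating TBS ether steers the next C–C bond anti and is kept to the end.

Step 4
Reactants: 5 (S)-8-(TBSO)-7-methyl-1,4-dioxaspiro[4.5]dec-6-ene
Product: 6 (S)-4-(TBSO)-3-methylcyclohex-2-en-1-one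
Conditions: pyridinium p-toluenesulfonate (20 mol %), acetone/H2O (9:1), 50 °C
Reagents that add atoms: water, O
Why: Mild acid-catalysed ketal hydrolysis unmasks the conjugated γ-silyloxy enone without touching the secondary TBS ether or the stereocentre.

Step 5
Reactants: 6 (S)-4-(TBSO)-3-methylcyclohex-2-en-1-one; 7 2-(2-bromoethyl)-1,3-dioxolane
Product: 9 (3S,4S)-4-(TBSO)-3-[2-(1,3-dioxolan-2-yl)ethyl]-3-methylcyclohexan-1-one, via trimethylsilyl enol ether 8 (not isolated)
Conditions: 7, Mg, THF, 25 °C; CuBr·SMe2 (20 mol %), TMSCl, THF, −78 → −30 °C; then K2CO3 (cat.), MeOH, 0 °C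
Reagents that add atoms: none
Why: Copper-catalysed, TMSCl-accelerated conjugate addition of the Grignard reagent (first half of the Helquist cyclopentene annulation) occurs anti to the adjacent OTBS group, setting the quaternary carbon with the chain trans and the methyl cis to oxygen; methanolysis of the silyl enol ether frees the ketone.

Step 6
Reactants: 9 (3S,4S)-4-(TBSO)-3-[2-(1,3-dioxolan-2-yl)ethyl]-3-methylcyclohexan-1-one
Product: 11 (7S,7aS)-7-(TBSO)-7a-methyl-1,2,5,6,7,7a-hexahydro-4H-inden-4-one, via keto aldehyde 10 (not isolated)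
Conditions: p-toluenesulfonic acid monohydrate (30 mol %), THF/H2O (10:1), 60 °C
Reagents that add atoms: none
Why: Acid hydrolysis of the dioxolane and intramolecular aldol condensation of the ketone α-carbon onto the aldehyde (five-membered ring closure, irreversible dehydration) give the bicyclic enone; no new stereocentre, and the hindered neopentylic TBS ether is expected to survive.

Step 7
Reactants: 11 (7S,7aS)-7-(TBSO)-7a-methyl-1,2,5,6,7,7a-hexahydro-4H-inden-4-one; 12 2-(TBSO)ethyl trifluoromethanesulfonate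
Product: 14 (5R,7S,7aS)-7-(TBSO)-5-[2-(TBSO)ethyl]-7a-methyl-1,2,5,6,7,7a-hexahydro-4H-inden-4-one, via lithium dienolate 13 (not isolated)
Conditions: LiN(iPr)2, THF, −78 °C; 12, −78 → −30 °C; then NaOMe (20 mol %), MeOH, 23 °C
Reagents that add atoms: none
Why: Kinetic α'-deprotonation gives the cross-conjugated dienolate, which is C-alkylated by the primary triflate (enolate alkylation); methoxide equilibration then places the C5 chain equatorial (5R) on the half-chair that holds the angular methyl axial and the OTBS group equatorial.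

Step 8
Reactants: 15 diphenylphosphine oxide; 16 (E)-1-bromobut-2-ene
Product: 17 (E)-but-2-en-1-yl(diphenyl)phosphine oxide
Conditions: NaH, THF, 0 → 23 °C; recrystallisation (EtOAc/hexane)
Reagents that add atoms: none
Why: Michaelis–Becker P-alkylation (SN2 at the primary allylic bromide) keeps the E geometry, and recrystallisation removes Z and branched isomers.

Step 9
Reactants: 14 (5R,7S,7aS)-7-(TBSO)-5-[2-(TBSO)ethyl]-7a-methyl-1,2,5,6,7,7a-hexahydro-4H-inden-4-one; 17 (E)-but-2-en-1-yl(diphenyl)phosphine oxide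
Product: 19 (3S,3aR,5R,7S,7aS)-7-(TBSO)-5-[2-(TBSO)ethyl]-3-[(2S,3E)-4-(diphenylphosphoryl)but-3-en-2-yl]-7a-methyloctahydro-4H-inden-4-one, via lithium enolate 18 (not isolated)
Conditions: 17, n-BuLi, THF, −78 °C; 14, −78 °C, 30 min; AcOH, −78 °C
Reagents that add atoms: none
Why: Conjugate (1,4) addition of the lithiated allylic phosphine oxide through its γ-carbon via a compact lithium-bridged (P=O···Li···O=C) chair-like ten-membered transition state: attack opposite the angular methyl sets C3, the E geometry places the crotyl methyl pseudo-equatorial and sets C1' (S), and kinetic C-protonation of enolate 18 on the face away from the chelated side chain gives the cis ring fusion (3aR).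

Step 10
Reactants: 19 (3S,3aR,5R,7S,7aS)-7-(TBSO)-5-[2-(TBSO)ethyl]-3-[(2S,3E)-4-(diphenylphosphoryl)but-3-en-2-yl]-7a-methyloctahydro-4H-inden-4-one
Product: 20 (2S)-2-[(3S,3aR,5R,7S,7aS)-7-(TBSO)-5-[2-(TBSO)ethyl]-7a-methyl-4-oxooctahydro-1H-inden-3-yl]propanal
Conditions: O3, CH2Cl2/MeOH (4:1), −78 °C; Me2S, −78 → 23 °C
Reagents that add atoms: ozone, [O-][O+]=O
Why: Ozonolysis with reductive work-up cleaves the only C=C (the vinylphosphine oxide) to the α-methyl aldehyde under neutral conditions, so the epimerisable C1' centre is kept.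

Step 11
Reactants: 20 (2S)-2-[(3S,3aR,5R,7S,7aS)-7-(TBSO)-5-[2-(TBSO)ethyl]-7a-methyl-4-oxooctahydro-1H-inden-3-yl]propanal; 21 4,4,5,5-tetramethyl-2-(propa-1,2-dien-1-yl)-1,3,2-dioxaborolane
Product: 22 (3S,3aR,5R,7S,7aS)-7-(TBSO)-5-[2-(TBSO)ethyl]-3-[(2S,3S)-3-hydroxyhex-5-yn-2-yl]-7a-methyloctahydro-4H-inden-4-one
Conditions: (S)-3,3'-bis(2,4,6-triisopropylphenyl)-1,1'-binaphthyl-2,2'-diyl hydrogen phosphate (10 mol %), 4 Å molecular sieves, toluene, −20 °C; aqueous work-up
Reagents that add atoms: none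
Why: Chiral phosphoric acid-catalysed propargylation with the allenylboronate (six-membered SE2' transition state) is chemoselective for the aldehyde over the hindered ketone; catalyst-controlled Si-face attack, matched with the Felkin–Anh preference of the α-methyl aldehyde, gives the (S)-carbinol with methyl and hydroxyl syn.

Step 12
Reactants: 22 (3S,3aR,5R,7S,7aS)-7-(TBSO)-5-[2-(TBSO)ethyl]-3-[(2S,3S)-3-hydroxyhex-5-yn-2-yl]-7a-methyloctahydro-4H-inden-4-one
Product: 23 (2S,3S)-2-[(3S,3aR,5R,7S,7aS)-7-(TBSO)-5-[2-(TBSO)ethyl]-7a-methyl-4-oxooctahydro-1H-inden-3-yl]hex-5-yn-3-yl propanoate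
Conditions: propanoic anhydride, 4-(dimethylamino)pyridine (10 mol %), Et3N, CH2Cl2, 23 °C
Reagents that add atoms: propanoic anhydride, CCC(=O)OC(=O)CC
Why: Nucleophile-catalysed acylation of the secondary alcohol (any cyclic hemiketal tautomer drains through the open form) installs the propanoate early.

Step 13
Reactants: 23 (2S,3S)-2-[(3S,3aR,5R,7S,7aS)-7-(TBSO)-5-[2-(TBSO)ethyl]-7a-methyl-4-oxooctahydro-1H-inden-3-yl]hex-5-yn-3-yl propanoate
Product: 24 (2S,3S)-2-[(3R,3aS,5R,7S,7aS)-7-(TBSO)-5-[2-(TBSO)ethyl]-7a-methyl-4-methylideneoctahydro-1H-inden-3-yl]hex-5-yn-3-yl propanoate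
Conditions: Zn, CH2Br2, TiCl4, THF (reagent aged at 5 °C); 23, CH2Cl2, 0 → 23 °C
Reagents that add atoms: dibromomethane, BrCBr
Why: Lombardo–Takai methylenation, whose non-basic gem-dizinc/titanium reagent converts the hindered, enolisable ketone into the exocyclic methylene without epimerising C3a or C5 and without attacking the ester.

Step 14
Reactants: 24 (2S,3S)-2-[(3R,3aS,5R,7S,7aS)-7-(TBSO)-5-[2-(TBSO)ethyl]-7a-methyl-4-methylideneoctahydro-1H-inden-3-yl]hex-5-yn-3-yl propanoate
Product: 26 (2S,3S)-2-[(3R,3aS,5R,7S,7aS)-7-(TBSO)-5-[2-(TBSO)ethyl]-7a-methyl-4-methylideneoctahydro-1H-inden-3-yl]hepta-5,6-dien-3-yl propanoate, via propargylic amine 25 (not isolated)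
Conditions: (CH2O)n, CuI (0.5 equiv), Cy2NH, 1,4-dioxane, 100 °C
Reagents that add atoms: formaldehyde (as paraformaldehyde), C=O
Why: Crabbé homologation: copper-mediated Mannich reaction to the propargylic amine, then intramolecular 1,5-hydride transfer and fragmentation, gives the terminal allene; no stereocentre is involved.

Step 15
Reactants: 26 (2S,3S)-2-[(3R,3aS,5R,7S,7aS)-7-(TBSO)-5-[2-(TBSO)ethyl]-7a-methyl-4-methylideneoctahydro-1H-inden-3-yl]hepta-5,6-dien-3-yl propanoate
Product: 27 (2S,3S)-2-[(3R,3aS,5R,7S,7aS)-7-(TBSO)-5-(2-hydroxyethyl)-7a-methyl-4-methylideneoctahydro-1H-inden-3-yl]hepta-5,6-dien-3-yl propanoate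
Conditions: (1S)-camphor-10-sulfonic acid (10 mol %), MeOH/CH2Cl2 (1:1), 0 °C
Reagents that add atoms: none
Why: Acid-catalysed methanolysis removes the unhindered primary TBS ether far faster than the neopentylic secondary one (selective desilylation).

Step 16
Reactants: 27 (2S,3S)-2-[(3R,3aS,5R,7S,7aS)-7-(TBSO)-5-(2-hydroxyethyl)-7a-methyl-4-methylideneoctahydro-1H-inden-3-yl]hepta-5,6-dien-3-yl propanoate
Product: 28 (2S,3S)-2-[(3R,3aS,5S,7S,7aS)-7-(TBSO)-7a-methyl-4-methylidene-5-(2-oxoethyl)octahydro-1H-inden-3-yl]hepta-5,6-dien-3-yl propanoate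
Conditions: Dess–Martin periodinane, pyridine, CH2Cl2, 0 → 23 °C
Reagents that add atoms: none
Why: Dess–Martin oxidation gives the aldehyde under buffered conditions that leave allene, alkene and ester untouched (the C5 descriptor changes by priority only).

Step 17
Reactants: 28 (2S,3S)-2-[(3R,3aS,5S,7S,7aS)-7-(TBSO)-7a-methyl-4-methylidene-5-(2-oxoethyl)octahydro-1H-inden-3-yl]hepta-5,6-dien-3-yl propanoate
Product: 29 macrocyclic bis-silyl ether: target skeleton with ring C closed by the C5'–C2'' bond, OTBS at C7, OTES at C2'', propanoate at C2', Z-alkene C4'=C5' (core 3R,3aS,5R,7S,7aS; 1'S,2'S,2''R)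
Conditions: Ni(cod)2 (cod = 1,5-cyclooctadiene, 20 mol %), (4S,5S)-1,3-bis(2-isopropylphenyl)-4,5-diphenylimidazolidin-2-ylidene (25 mol %, from its tetrafluoroborate salt and KOtBu), Et3SiH (3 equiv), THF, 23 °C, syringe-pump addition of 28 to 0.002 M
Reagents that add atoms: triethylsilane, CC[SiH](CC)CC
Why: Proposed new method: intramolecular (macrocyclising) nickel-catalysed reductive coupling of a monosubstituted allene with an aldehyde; zerovalent nickel bearing the carbene binds the aldehyde and the terminal C=C of the allene and undergoes oxidative cyclisation with C–C bond formation at the central allene carbon (C5') to an oxanickelacycle carrying a nickel-bound η3-allyl, Et3SiH cleaves the Ni–O bond (O–SiEt3) and leaves Ni–H, and C–H reductive elimination at the unsubstituted allyl terminus turns the allene CH2 into the C5' methyl and gives the trisubstituted alkene with C3' and C2'' cis (Z), the geometry that also fits the eleven-membered ring; the C2-symmetric carbene is intended to direct the alkenyl carbon to the Si face of the aldehyde (2''R), though its sense of induction is not predictable in advance; closest known reaction type is the intermolecular nickel/N-heterocyclic carbene three-component coupling of allenes, aldehydes and silanes to Z-allylic silyl ethers, together with nickel-catalysed reductive ynal macrocyclisations; not yet shown are the ring-closing mode, a terminal allene and ligand control of the carbinol centre in a macrocycle.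

Step 18
Reactants: 29 macrocyclic bis-silyl ether
Product: 30 macrocyclic diol: free hydroxyls at C7 and C2'', propanoate at C2' (configuration as 29)
Conditions: HF·pyridine, pyridine, THF, 0 → 23 °C
Reagents that add atoms: none
Why: Fluoride-mediated cleavage of both silyl ethers in a buffered medium that avoids acyl migration and allylic ionisation.

Step 19
Reactants: 30 macrocyclic diol
Product: 31 CNP0239696.1 (trinervitane-type triester: acetates at C7 and C2'', propanoate at C2')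
Conditions: Ac2O, 4-(dimethylamino)pyridine, pyridine, CH2Cl2, 23 °C
Reagents that add atoms: acetic anhydride, CC(=O)OC(C)=O
Why: Nucleophile-catalysed acetylation of both secondary hydroxyls (the allylic one fast, the neopentylic one slower) completes the triester without touching any stereocentre.

**Compound list**
1 | 7-methyl-1,4-dioxaspiro[4.5]decan-8-one (racemic) | CC1CC2(CCC1=O)OCCO2 | starting material
2 | trimethyl[(7-methyl-1,4-dioxaspiro[4.5]dec-7-en-8-yl)oxy]silane | CC1=C(O[Si](C)(C)C)CCC2(C1)OCCO2 | intermediate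
3 | 7-methyl-1,4-dioxaspiro[4.5]dec-6-en-8-one | CC1=CC2(CCC1=O)OCCO2 | intermediate
4 | (S)-7-methyl-1,4-dioxaspiro[4.5]dec-6-en-8-ol | C12(OCCO2)CC[C@H](O)C(C)=C1 | intermediate
5 | (S)-8-(TBSO)-7-methyl-1,4-dioxaspiro[4.5]dec-6-ene | C12(OCCO2)CC[C@H](O[Si](C)(C)C(C)(C)C)C(C)=C1 | intermediate
6 | (S)-4-(TBSO)-3-methylcyclohex-2-en-1-one | O=C1CC[C@H](O[Si](C)(C)C(C)(C)C)C(C)=C1 | intermediate
7 | 2-(2-bromoethyl)-1,3-dioxolane | BrCCC1OCCO1 | starting material
8 | 1-trimethylsilyl enol ether of 9 (enol double bond C1=C2; 3S,4S) | C[Si](C)(C)OC=1CC[C@H](O[Si](C)(C)C(C)(C)C)[C@@](C)(CCC2OCCO2)C=1 | intermediate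
9 | (3S,4S)-4-(TBSO)-3-[2-(1,3-dioxolan-2-yl)ethyl]-3-methylcyclohexan-1-one | O=C1CC[C@H](O[Si](C)(C)C(C)(C)C)[C@@](C)(CCC2OCCO2)C1 | intermediate
10 | 3-[(1S,2S)-2-(TBSO)-1-methyl-5-oxocyclohexyl]propanal | O=C1CC[C@H](O[Si](C)(C)C(C)(C)C)[C@@](C)(CCC=O)C1 | intermediate
11 | (7S,7aS)-7-(TBSO)-7a-methyl-1,2,5,6,7,7a-hexahydro-4H-inden-4-one | O=C1CC[C@H](O[Si](C)(C)C(C)(C)C)[C@@]3(C)CCC=C13 | intermediate
12 | 2-(TBSO)ethyl trifluoromethanesulfonate | CC(C)(C)[Si](C)(C)OCCOS(=O)(=O)C(F)(F)F | starting material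
13 | lithium dienolate of 11 (O–Li on C4; C4=C5 and C3=C3a) | [Li]OC1=CC[C@H](O[Si](C)(C)C(C)(C)C)[C@@]3(C)CCC=C13 | intermediate
14 | (5R,7S,7aS)-7-(TBSO)-5-[2-(TBSO)ethyl]-7a-methyl-1,2,5,6,7,7a-hexahydro-4H-inden-4-one | O=C1[C@H](CCO[Si](C)(C)C(C)(C)C)C[C@H](O[Si](C)(C)C(C)(C)C)[C@@]3(C)CCC=C13 | intermediate
15 | diphenylphosphine oxide | O=[PH](c1ccccc1)c1ccccc1 | starting material
16 | (E)-1-bromobut-2-ene (crotyl bromide) | C/C=C/CBr | starting material
17 | (E)-but-2-en-1-yl(diphenyl)phosphine oxide | C/C=C/CP(=O)(c1ccccc1)c1ccccc1 | intermediate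
18 | lithium enolate of 19 (O–Li on C4; C3a=C4) | [Li]OC=1[C@H](CCO[Si](C)(C)C(C)(C)C)C[C@H](O[Si](C)(C)C(C)(C)C)[C@@]3(C)CC[C@@H]([C@H](C)/C=C/P(=O)(c4ccccc4)c4ccccc4)C=13 | intermediate
19 | (3S,3aR,5R,7S,7aS)-7-(TBSO)-5-[2-(TBSO)ethyl]-3-[(2S,3E)-4-(diphenylphosphoryl)but-3-en-2-yl]-7a-methyloctahydro-4H-inden-4-one | O=C1[C@H](CCO[Si](C)(C)C(C)(C)C)C[C@H](O[Si](C)(C)C(C)(C)C)[C@@]3(C)CC[C@@H]([C@H](C)/C=C/P(=O)(c4ccccc4)c4ccccc4)[C@@H]13 | intermediate
20 | (2S)-2-[(3S,3aR,5R,7S,7aS)-7-(TBSO)-5-[2-(TBSO)ethyl]-7a-methyl-4-oxooctahydro-1H-inden-3-yl]propanal | O=C1[C@H](CCO[Si](C)(C)C(C)(C)C)C[C@H](O[Si](C)(C)C(C)(C)C)[C@@]3(C)CC[C@@H]([C@H](C)C=O)[C@@H]13 | intermediate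
21 | 4,4,5,5-tetramethyl-2-(propa-1,2-dien-1-yl)-1,3,2-dioxaborolane (allenylboronic acid pinacol ester) | C=C=CB1OC(C)(C)C(C)(C)O1 | starting material
22 | (3S,3aR,5R,7S,7aS)-7-(TBSO)-5-[2-(TBSO)ethyl]-3-[(2S,3S)-3-hydroxyhex-5-yn-2-yl]-7a-methyloctahydro-4H-inden-4-one | O=C1[C@H](CCO[Si](C)(C)C(C)(C)C)C[C@H](O[Si](C)(C)C(C)(C)C)[C@@]3(C)CC[C@@H]([C@H](C)[C@@H](O)CC#C)[C@@H]13 | intermediate
23 | (2S,3S)-2-[(3S,3aR,5R,7S,7aS)-7-(TBSO)-5-[2-(TBSO)ethyl]-7a-methyl-4-oxooctahydro-1H-inden-3-yl]hex-5-yn-3-yl propanoate | O=C1[C@H](CCO[Si](C)(C)C(C)(C)C)C[C@H](O[Si](C)(C)C(C)(C)C)[C@@]3(C)CC[C@@H]([C@H](C)[C@@H](OC(=O)CC)CC#C)[C@@H]13 | intermediate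
24 | (2S,3S)-2-[(3R,3aS,5R,7S,7aS)-7-(TBSO)-5-[2-(TBSO)ethyl]-7a-methyl-4-methylideneoctahydro-1H-inden-3-yl]hex-5-yn-3-yl propanoate | C=C1[C@H](CCO[Si](C)(C)C(C)(C)C)C[C@H](O[Si](C)(C)C(C)(C)C)[C@@]3(C)CC[C@@H]([C@H](C)[C@@H](OC(=O)CC)CC#C)[C@@H]13 | intermediate
25 | (2S,3S)-7-(dicyclohexylamino)-2-[core as in 24]hept-5-yn-3-yl propanoate | C=C1[C@H](CCO[Si](C)(C)C(C)(C)C)C[C@H](O[Si](C)(C)C(C)(C)C)[C@@]3(C)CC[C@@H]([C@H](C)[C@@H](OC(=O)CC)CC#CCN(C4CCCCC4)C4CCCCC4)[C@@H]13 | intermediate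
26 | (2S,3S)-2-[(3R,3aS,5R,7S,7aS)-7-(TBSO)-5-[2-(TBSO)ethyl]-7a-methyl-4-methylideneoctahydro-1H-inden-3-yl]hepta-5,6-dien-3-yl propanoate | C=C1[C@H](CCO[Si](C)(C)C(C)(C)C)C[C@H](O[Si](C)(C)C(C)(C)C)[C@@]3(C)CC[C@@H]([C@H](C)[C@@H](OC(=O)CC)CC=C=C)[C@@H]13 | intermediate
27 | (2S,3S)-2-[(3R,3aS,5R,7S,7aS)-7-(TBSO)-5-(2-hydroxyethyl)-7a-methyl-4-methylideneoctahydro-1H-inden-3-yl]hepta-5,6-dien-3-yl propanoate | C=C1[C@H](CCO)C[C@H](O[Si](C)(C)C(C)(C)C)[C@@]3(C)CC[C@@H]([C@H](C)[C@@H](OC(=O)CC)CC=C=C)[C@@H]13 | intermediate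
28 | (2S,3S)-2-[(3R,3aS,5S,7S,7aS)-7-(TBSO)-7a-methyl-4-methylidene-5-(2-oxoethyl)octahydro-1H-inden-3-yl]hepta-5,6-dien-3-yl propanoate | C=C1[C@H](CC=O)C[C@H](O[Si](C)(C)C(C)(C)C)[C@@]3(C)CC[C@@H]([C@H](C)[C@@H](OC(=O)CC)CC=C=C)[C@@H]13 | intermediate
29 | macrocyclic bis-silyl ether (OTBS at C7, OTES at C2'', propanoate at C2'; Z-alkene; core 3R,3aS,5R,7S,7aS; 1'S,2'S,2''R) | C=C1[C@H]2C[C@H](O[Si](C)(C)C(C)(C)C)[C@@]3(C)CC[C@@H]([C@H](C)[C@@H](OC(=O)CC)C/C=C(/C)[C@H](O[Si](CC)(CC)CC)C2)[C@@H]13 | intermediate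
30 | macrocyclic diol (OH at C7 and C2'', propanoate at C2'; configuration as 29) | C=C1[C@H]2C[C@H](O)[C@@]3(C)CC[C@@H]([C@H](C)[C@@H](OC(=O)CC)C/C=C(/C)[C@H](O)C2)[C@@H]13 | intermediate
31 | CNP0239696.1 (acetates at C7 and C2'', propanoate at C2'; core 3R,3aS,5R,7S,7aS; 1'S,2'S,2''R; Z) | C=C1[C@H]2C[C@H](OC(C)=O)[C@@]3(C)CC[C@@H]([C@H](C)[C@@H](OC(=O)CC)C/C=C(/C)[C@H](OC(C)=O)C2)[C@@H]13 | target

**Step count and risks**
Total steps: 19 (18 in the main line plus step 8 for reagent 17). Longest linear sequence: 18 steps (1–7 and 9–19) from 1.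

The three steps most likely to fail:

Step 17 (proposed new macrocyclisation). Risks are oligomerisation, coupling through the other allene π-bond (exocyclic methylene isomer), simple hydrosilylation, and the wrong face at C2''; the antipodal carbene is the first variable to try. Fallback with known chemistry, setting out from 20 and returning at 30: Brown allylation of 20 with (−)-Ipc2B(allyl) (Et2O, −78 °C; NaOH/H2O2; Si-face attack) gives homoallylic alcohol F1. Propanoic anhydride with 4-(dimethylamino)pyridine gives propanoate F2. Ozonolysis (O3; Me2S; the terminal alkene is the only C=C at this stage) gives aldehyde F3. Stork–Zhao olefination with Ph3P=C(CH3)I (from (1-iodoethyl)triphenylphosphonium iodide and NaN(SiMe3)2, THF, −78 °C; aldehyde-selective) gives (Z)-vinyl iodide F4. Lombardo methylenation as in step 13 gives methylene compound F5, camphorsulfonic acid in MeOH gives primary alcohol F6, and Dess–Martin oxidation gives iodo aldehyde F7. Nozaki–Hiyama–Kishi macrocyclisation (CrCl2, NiCl2 1 mol %, DMSO/THF, 0.002 M, 23 °C), which keeps the alkenyl iodide geometry, gives macrocyclic allylic alcohol F8. HF·pyridine then removes the remaining TBS group to give 30, which is acetylated as in step 19.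

Step 9 (conjugate crotylation). Risks are 1,2- or α-attack, a wrong C3/C1' relationship if the chelated transition state is not followed on this s-cis enone, and trans ring fusion on protonation. Fallback with known chemistry, setting out from 14 and returning at 20: Hosomi–Sakurai conjugate crotylation of 14 with (Z)-crotyltrimethylsilane and TiCl4 (CH2Cl2, −78 °C) runs through an open synclinal transition state and attacks opposite the angular methyl. It gives vinyl ketone F9, and ozonolysis (O3; Me2S) of its only C=C returns 20.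

Step 5 (quaternary carbon next to the OTBS group). The cuprate addition to a β,β-disubstituted, γ-silyloxy enone may be slow or give reduction.

**Further compounds**
F1 | step 17 | homoallylic alcohol (allylation product of 20; 2'S) | O=C1[C@H](CCO[Si](C)(C)C(C)(C)C)C[C@H](O[Si](C)(C)C(C)(C)C)[C@@]3(C)CC[C@@H]([C@H](C)[C@@H](O)CC=C)[C@@H]13
F2 | step 17 | propanoate of F1 | O=C1[C@H](CCO[Si](C)(C)C(C)(C)C)C[C@H](O[Si](C)(C)C(C)(C)C)[C@@]3(C)CC[C@@H]([C@H](C)[C@@H](OC(=O)CC)CC=C)[C@@H]13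
F3 | step 17 | β-propanoyloxy aldehyde | O=C1[C@H](CCO[Si](C)(C)C(C)(C)C)C[C@H](O[Si](C)(C)C(C)(C)C)[C@@]3(C)CC[C@@H]([C@H](C)[C@@H](OC(=O)CC)CC=O)[C@@H]13
F4 | step 17 | (Z)-vinyl iodide (C4 ketone) | O=C1[C@H](CCO[Si](C)(C)C(C)(C)C)C[C@H](O[Si](C)(C)C(C)(C)C)[C@@]3(C)CC[C@@H]([C@H](C)[C@@H](OC(=O)CC)C/C=C(/C)I)[C@@H]13
F5 | step 17 | (Z)-vinyl iodide with C4 methylidene | C=C1[C@H](CCO[Si](C)(C)C(C)(C)C)C[C@H](O[Si](C)(C)C(C)(C)C)[C@@]3(C)CC[C@@H]([C@H](C)[C@@H](OC(=O)CC)C/C=C(/C)I)[C@@H]13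
F6 | step 17 | primary alcohol of F5 | C=C1[C@H](CCO)C[C@H](O[Si](C)(C)C(C)(C)C)[C@@]3(C)CC[C@@H]([C@H](C)[C@@H](OC(=O)CC)C/C=C(/C)I)[C@@H]13
F7 | step 17 | iodo aldehyde | C=C1[C@H](CC=O)C[C@H](O[Si](C)(C)C(C)(C)C)[C@@]3(C)CC[C@@H]([C@H](C)[C@@H](OC(=O)CC)C/C=C(/C)I)[C@@H]13
F8 | step 17 | macrocyclic allylic alcohol (OTBS at C7, free OH at C2'') | C=C1[C@H]2C[C@H](O[Si](C)(C)C(C)(C)C)[C@@]3(C)CC[C@@H]([C@H](C)[C@@H](OC(=O)CC)C/C=C(/C)[C@H](O)C2)[C@@H]13
F9 | step 9 | vinyl ketone (3-[(2R)-but-3-en-2-yl] analogue of 19) | O=C1[C@H](CCO[Si](C)(C)C(C)(C)C)C[C@H](O[Si](C)(C)C(C)(C)C)[C@@]3(C)CC[C@@H]([C@H](C)C=C)[C@@H]13
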